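The C3=C4–C4a=C5 diene of the target runs across the fusion of carbocyclic ring A and pyran ring B, with C4–C4a as its central bond; read backwards, this is an ethynyl group on C8a flanked by a C5 vinyl group and a C3 methylene enol ether. A single ruthenium-catalysed dienyne metathesis cascade on that open chain forms both ring double bonds and closes both rings without touching a stereocentre. The precursor, with all five hydroxyls as triethylsilyl ethers and C6 still a carbinol, comes from esterifying a C1 alcohol (C7 from an asymmetric epoxidation, C8/C8a from an anti allenylzinc addition) with a D-isoleucine-derived enoic acid and methylenating the ester. Fluoride and MnO2 finish.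

Key step: step 24

Remark: atoms carry the isochromenone numbering (C1, O2, C3, C4, C4a, C5–C8, C8a; side chain C1'–C7'; ring A carbocycle, ring B pyran); the configurations of 29 and 30 map onto the target atom by atom, C6 is carried as one arbitrary epimer because it ends as the ketone, and (4-methoxybenzyloxy)acetaldehyde is taken as a catalogue aldehyde.

**Alcohol half: aldehyde 9**

Step 1
Reactants: 1 acrolein; 2 ethyl 2-(triphenylphosphoranylidene)propanoate
Product: 3 ethyl (2E)-2-methylpenta-2,4-dienoate
Conditions: CH2Cl2, 0 °C to rt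
Reagents that add atoms: none
Why: Wittig olefination with a stabilised α-branched ylide should give the (E)-trisubstituted enoate and leave the vinyl group of acrolein untouched.

Step 2
Reactants: 3 ethyl (2E)-2-methylpenta-2,4-dienoate
Product: 4 (2E)-2-methylpenta-2,4-dien-1-ol
Conditions: DIBAL-H (2.2 equiv), CH2Cl2, −78 °C; Rochelle salt work-up
Reagents that add atoms: none
Why: 1,2-Reduction of a conjugated ester by DIBAL-H should deliver the allylic alcohol without touching the diene.

Step 3
Reactants: 4 (2E)-2-methylpenta-2,4-dien-1-ol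
Product: 5 [(2S,3S)-3-ethenyl-2-methyloxiran-2-yl]methanol
Conditions: Ti(OiPr)4 (10 mol%), L-(+)-diisopropyl tartrate (12 mol%), t-BuOOH, 4 Å molecular sieves, CH2Cl2, −20 °C
Reagents that add atoms: tert-butyl hydroperoxide, CC(C)(C)OO
Why: Sharpless asymmetric epoxidation touches only the allylic-alcohol alkene, and the L-(+)-tartrate ligand delivers oxygen to the face that gives the (2S,3S)-epoxide, which fixes the future C7 centre.

Step 4
Reactants: 5 [(2S,3S)-3-ethenyl-2-methyloxiran-2-yl]methanol
Product: 6 (3R,4S)-4,5-dihydroxy-4-methylpent-1-en-3-yl benzoate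
Conditions: PhCO2H (1.2 equiv), Ti(OiPr)4 (1.5 equiv), CH2Cl2, rt
Reagents that add atoms: benzoic acid, O=C(O)c1ccccc1
Why: Titanium-assisted opening of a 2,3-epoxy alcohol by a carboxylic acid occurs at C3, here also the allylic carbon, with inversion, so the C2–O bond (future C7) is never broken and the inverted carbinol is the future C6, which is erased later.

Step 5
Reactants: 6 (3R,4S)-4,5-dihydroxy-4-methylpent-1-en-3-yl benzoate
Product: 7 (2S,3R)-2-methylpent-4-ene-1,2,3-triol
Conditions: K2CO3 (0.2 equiv), MeOH, rt; filtration, no aqueous work-up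
Reagents that add atoms: none
Why: Base-catalysed methanolysis (transesterification) removes the benzoate, and any acyl migration in 6 is harmless because every regioisomer converges on the same triol.

Step 6
Reactants: 7 (2S,3R)-2-methylpent-4-ene-1,2,3-triol
Product: 8 (2S,3R)-2-methyl-1,2,3-tris(triethylsilyloxy)pent-4-ene
Conditions: TESOTf (3.6 equiv), 2,6-lutidine, CH2Cl2, −78 to 0 °C
Reagents that add atoms: triethylsilyl trifluoromethanesulfonate, CC[Si](CC)(CC)OS(=O)(=O)C(F)(F)F
Why: A silyl triflate with a hindered pyridine base silylates primary, secondary and tertiary hydroxyls alike (silyl ether formation), so one fully protected compound should result.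

Step 7
Reactants: 8 (2S,3R)-2-methyl-1,2,3-tris(triethylsilyloxy)pent-4-ene
Product: 9 (2R,3R)-2-methyl-2,3-bis(triethylsilyloxy)pent-4-enal
Conditions: (COCl)2, DMSO, CH2Cl2, −78 to −30 °C; Et3N
Reagents that add atoms: none
Why: Under Swern conditions a primary triethylsilyl ether is cleaved and oxidised in one operation while secondary and tertiary triethylsilyl ethers survive, and the quaternary α-carbon rules out epimerisation of the aldehyde.

**Allenylzinc precursor: mesylate 14**

Step 8
Reactants: 10 2-[(4-methoxyphenyl)methoxy]acetaldehyde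
Product: 11 rac-1-[(4-methoxyphenyl)methoxy]-4-(trimethylsilyl)but-3-yn-2-ol
Conditions: Me3SiC≡CH, n-BuLi, THF, −78 °C; then 10; aqueous NH4Cl
Reagents that add atoms: ethynyltrimethylsilane, C#C[Si](C)(C)C
Why: 1,2-Addition of a lithium acetylide to the aldehyde gives the racemic propargylic alcohol, whose stereocentre is set two steps later.

Step 9
Reactants: 11 rac-1-[(4-methoxyphenyl)methoxy]-4-(trimethylsilyl)but-3-yn-2-ol
Product: 12 1-[(4-methoxyphenyl)methoxy]-4-(trimethylsilyl)but-3-yn-2-one
Conditions: MnO2 (excess), CH2Cl2, rt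
Reagents that add atoms: none
Why: MnO2 oxidises propargylic alcohols selectively to ynones and leaves the 4-methoxybenzyl ether and the silylalkyne alone.

Step 10
Reactants: 12 1-[(4-methoxyphenyl)methoxy]-4-(trimethylsilyl)but-3-yn-2-one
Product: 13 (2R)-1-[(4-methoxyphenyl)methoxy]-4-(trimethylsilyl)but-3-yn-2-ol
Conditions: RuCl[(S,S)-TsDPEN](p-cymene) (2 mol%), i-PrOH, rt
Reagents that add atoms: none
Why: Noyori asymmetric transfer hydrogenation of an ynone places hydride on the face set by the (S,S)-ligand with the alkyne as the π-directing group, which should give the (R)-carbinol here (R because the CH2O branch outranks the alkyne).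

Step 11
Reactants: 13 (2R)-1-[(4-methoxyphenyl)methoxy]-4-(trimethylsilyl)but-3-yn-2-ol
Product: 14 (2R)-1-[(4-methoxyphenyl)methoxy]-4-(trimethylsilyl)but-3-yn-2-yl methanesulfonate
Conditions: MsCl, Et3N, CH2Cl2, −20 °C
Reagents that add atoms: methanesulfonyl chloride, CS(=O)(=O)Cl
Why: Sulfonylation of the secondary alcohol proceeds with retention and gives the propargylic mesylate needed for the SN2' palladation.

**Alcohol half: union to alcohol 18**

Step 12
Reactants: 9 (2R,3R)-2-methyl-2,3-bis(triethylsilyloxy)pent-4-enal; 14 (2R)-1-[(4-methoxyphenyl)methoxy]-4-(trimethylsilyl)but-3-yn-2-yl methanesulfonate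
Product: 16 (2S,3R,4S,5R)-1-[(4-methoxyphenyl)methoxy]-4-methyl-4,5-bis(triethylsilyloxy)-2-[(trimethylsilyl)ethynyl]hept-6-en-3-ol, via allenylzinc reagent 15 (not isolated)
Conditions: Pd(OAc)2 (5 mol%), PPh3 (5 mol%), Et2Zn (3 equiv), THF, −78 to −20 °C
Reagents that add atoms: none
Why: Marshall propargylation, in which zerovalent palladium displaces the mesylate in an anti SN2' sense, transmetalation to zinc keeps the allene configuration and the allenylzinc adds through a closed SE2' transition state, so that C8a is set by the reagent (net inversion of the mesylate carbon), the C8/C8a anti relationship by the cyclic transition state, and the C8 face by reagent control, which must dominate the own bias of the quaternary α-silyloxy aldehyde.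

Step 13
Reactants: 16 (2S,3R,4S,5R)-1-[(4-methoxyphenyl)methoxy]-4-methyl-4,5-bis(triethylsilyloxy)-2-[(trimethylsilyl)ethynyl]hept-6-en-3-ol
Product: 17 4-methoxybenzyl ether of 18 (the C8 triethylsilyl ether of 16)
Conditions: TESOTf (1.5 equiv), 2,6-lutidine, CH2Cl2, 0 °C to rt
Reagents that add atoms: triethylsilyl trifluoromethanesulfonate, CC[Si](CC)(CC)OS(=O)(=O)C(F)(F)F
Why: Silyl triflate silylation should cap the hindered secondary C8 hydroxyl, while the 4-methoxybenzyl ether, the silylalkyne and the alkene are inert.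

Step 14
Reactants: 17 4-methoxybenzyl ether of 18
Product: 18 (2S,3R,4R,5R)-4-methyl-3,4,5-tris(triethylsilyloxy)-2-[(trimethylsilyl)ethynyl]hept-6-en-1-ol
Conditions: DDQ (1.3 equiv), CH2Cl2/pH 7 buffer, 0 °C
Reagents that add atoms: none
Why: Oxidative cleavage of a 4-methoxybenzyl ether by DDQ in wet solvent frees only the primary C1 hydroxyl, since silyl ethers, the silylalkyne and the isolated vinyl group do not react.

**Acid half: acid 26**

Step 15
Reactants: 19 D-isoleucine
Product: 21 (2R,3R)-2-hydroxy-3-methylpentanoic acid, via alpha-lactone 20 (not isolated)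
Conditions: NaNO2, 1 M H2SO4, 0 °C to rt
Reagents that add atoms: water, O
Why: Diazotisation of an α-amino acid proceeds with overall retention by double inversion through the α-lactone, so C2 and C3 of D-isoleucine become C4' and C5' unchanged.

Step 16
Reactants: 21 (2R,3R)-2-hydroxy-3-methylpentanoic acid
Product: 22 (3R,4R)-3-hydroxy-4-methylhexan-2-one
Conditions: MeLi (3.5 equiv), Et2O, 0 °C to rt; inverse quench into cold aqueous NH4Cl
Reagents that add atoms: methyllithium, [Li]C
Why: Addition of methyllithium to the lithium carboxylate stops at the gem-dialkoxide, which collapses to the methyl ketone only on work-up (carboxylic acid to ketone), and the α-centre is shielded from enolisation as its alkoxide.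

Step 17
Reactants: 22 (3R,4R)-3-hydroxy-4-methylhexan-2-one
Product: 23 (3R,4R,5R)-3,5-dimethylhept-1-ene-3,4-diol
Conditions: CH2=CHMgBr (3 equiv), THF, −78 to 0 °C
Reagents that add atoms: vinylmagnesium bromide, C=C[Mg]Br
Why: Grignard addition to an α-hydroxy ketone under Cram chelate control, in which magnesium bridges the alkoxide and carbonyl oxygens and the vinyl group attacks from the side of the α-hydrogen, away from the sec-butyl group, should set C3' as R.

Step 18
Reactants: 23 (3R,4R,5R)-3,5-dimethylhept-1-ene-3,4-diol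
Product: 24 methyl (2E,4R,5R,6R)-4,5-dihydroxy-4,6-dimethyloct-2-enoate
Conditions: methyl acrylate (5 equiv), second-generation Hoveyda–Grubbs catalyst, RuCl2(H2IMes)(=CH-C6H4-2-OiPr) (5 mol%), CH2Cl2, 40 °C
Reagents that add atoms: methyl acrylate, C=CC(=O)OC
Why: Olefin cross-metathesis between a free tertiary allylic alcohol and an acrylate is selective because neither partner homodimerises readily, and it gives the (E)-enoate.

Step 19
Reactants: 24 methyl (2E,4R,5R,6R)-4,5-dihydroxy-4,6-dimethyloct-2-enoate
Product: 25 methyl (2E,4R,5R,6R)-4,6-dimethyl-4,5-bis(triethylsilyloxy)oct-2-enoate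
Conditions: TESOTf (3 equiv), 2,6-lutidine, CH2Cl2, 0 °C to rt
Reagents that add atoms: triethylsilyl trifluoromethanesulfonate, CC[Si](CC)(CC)OS(=O)(=O)C(F)(F)F
Why: The silyl triflate silylates both the secondary and the tertiary hydroxyl, and the enoate is inert.

Step 20
Reactants: 25 methyl (2E,4R,5R,6R)-4,6-dimethyl-4,5-bis(triethylsilyloxy)oct-2-enoate
Product: 26 (2E,4R,5R,6R)-4,6-dimethyl-4,5-bis(triethylsilyloxy)oct-2-enoic acid
Conditions: LiOH·H2O, THF/MeOH/H2O, rt; acidification to pH 5 with aqueous NaH2PO4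
Reagents that add atoms: lithium hydroxide, [Li+].[OH-]
Why: Saponification of the unhindered methyl ester should be clean because the γ-carbon is quaternary, so the double bond cannot leave conjugation, and triethylsilyl ethers tolerate aqueous LiOH at room temperature.

**Union, cascade and endgame**

Step 21
Reactants: 18 (2S,3R,4R,5R)-4-methyl-3,4,5-tris(triethylsilyloxy)-2-[(trimethylsilyl)ethynyl]hept-6-en-1-ol; 26 (2E,4R,5R,6R)-4,6-dimethyl-4,5-bis(triethylsilyloxy)oct-2-enoic acid
Product: 27 (2S,3R,4R,5R)-4-methyl-3,4,5-tris(triethylsilyloxy)-2-[(trimethylsilyl)ethynyl]hept-6-en-1-yl (2E,4R,5R,6R)-4,6-dimethyl-4,5-bis(triethylsilyloxy)oct-2-enoate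
Conditions: EDC·HCl, DMAP, CH2Cl2, 0 °C to rt
Reagents that add atoms: none
Why: Carbodiimide esterification with DMAP catalysis (Steglich) joins the only free hydroxyl of 18 to the acid without touching a stereocentre.

Step 22
Reactants: 27 ester of 18 with 26
Product: 28 C3 methylene enol ether of 27 (ester C=O replaced by C=CH2, a 2-alkoxy-1,3-diene; alkyne still carrying SiMe3)
Conditions: Cp2TiMe2 (3 equiv), toluene, 70 °C, dark; filtration through basic alumina
Reagents that add atoms: dimethyltitanocene, C[Ti](C)(C1C=CC=C1)C1C=CC=C1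
Why: Petasis methylenation, in which thermally generated Cp2Ti=CH2 turns the ester carbonyl into the 1,1-disubstituted enol ether (an enoate giving the 2-alkoxy-1,3-diene), should work while the bulky silyl group keeps the alkyne away from the titanium carbene.

Step 23
Reactants: 28 silylalkyne enol ether
Product: 29 open-chain cascade precursor (28 with a free ethynyl group on C8a; C3 methylene enol ether, C5 vinyl group, OSiEt3 on C6, C7, C8, C3' and C4')
Conditions: K2CO3 (0.5 equiv), MeOH/THF, 0 °C to rt
Reagents that add atoms: none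
Why: Carbonate-catalysed methanolysis of the alkynyl C–Si bond is far faster than attack on hindered triethylsilyl ethers, and the enol ether is stable to base.

Step 24
Reactants: 29 open-chain cascade precursor
Product: 30 (6R,7R,8R,8aS)-3-[(1E,3R,4R,5R)-3,5-dimethyl-3,4-bis(triethylsilyloxy)hept-1-en-1-yl]-7-methyl-6,7,8-tris(triethylsilyloxy)-6,7,8,8a-tetrahydro-1H-isochromene
Conditions: second-generation Hoveyda–Grubbs catalyst, RuCl2(H2IMes)(=CH-C6H4-2-OiPr) (10 mol%), degassed toluene (0.005 M), 80 °C
Reagents that add atoms: none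
Why: Tandem ring-closing dienyne metathesis: the catalyst loads as an alkylidene on the monosubstituted C5 vinyl group, adds to the C8a ethynyl group so that C5 bonds to C4a (exo mode, six-membered carbocycle ring A) and the metal moves to C4 as a vinylcarbene, and this carbene closes on the C3=CH2 enol ether (six-membered pyran ring B through C4, C4a, C8a, C1, O2 and C3) and leaves as Ru=CH2, so that ethylene is the only by-product. The closest known reaction types are dienyne ring-closing metathesis to fused bicyclic 1,3-dienes and ring-closing metathesis onto acyclic enol ethers made by ester methylenation; ending the dienyne relay on a 2-alkoxy-1,3-diene joins the two and is the one real uncertainty of the route. No stereocentre is created, and C6, C7, C8, C8a, C3', C4' and C5' are spectators. The selectivity needed is loading at C5 and not at the C1'=C2' alkene or the enol ether, and the substrate should secure it because the C5 vinyl group is the only monosubstituted alkene, the C1'=C2' alkene is 1,2-disubstituted next to the fully substituted silylated C3' carbinol, and the 1,1-disubstituted enol ether is so poor an initiation site that it acts only as the terminating olefin and no inert alkoxycarbene should accumulate. High dilution is used to suppress intermolecular reaction of the terminal alkyne.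

Step 25
Reactants: 30 bicyclic dienol ether
Product: 31 (6R,7R,8R,8aS)-3-[(1E,3R,4R,5R)-3,4-dihydroxy-3,5-dimethylhept-1-en-1-yl]-7-methyl-6,7,8,8a-tetrahydro-1H-isochromene-6,7,8-triol
Conditions: TBAF (6 equiv), THF, 0 °C to rt; non-acidic work-up
Reagents that add atoms: none
Why: Fluoride-induced desilylation removes all five triethylsilyl groups under basic conditions that the acid-sensitive dienol ether should tolerate.

Step 26
Reactants: 31 pentaol
Product: 32 (7S,8R,8aS)-3-[(1E,3R,4R,5R)-3,4-dihydroxy-3,5-dimethylhept-1-en-1-yl]-7,8-dihydroxy-7-methyl-1,7,8,8a-tetrahydro-6H-isochromen-6-one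
Conditions: MnO2 (activated, excess), EtOAc, rt
Reagents that add atoms: none
Why: MnO2 oxidises only allylic secondary alcohols, so the dienylic C6 carbinol should become the conjugated ketone while the tertiary C3' hydroxyl and the non-allylic C8 and C4' hydroxyls stay, which also erases the C6 centre.

**Compound list**

1 | acrolein | C=CC=O | starting material
2 | ethyl 2-(triphenylphosphoranylidene)propanoate | CCOC(=O)C(C)=P(c1ccccc1)(c1ccccc1)c1ccccc1 | starting material
3 | ethyl (2E)-2-methylpenta-2,4-dienoate | CCOC(=O)/C(C)=C/C=C | intermediate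
4 | (2E)-2-methylpenta-2,4-dien-1-ol | OC/C(C)=C/C=C | intermediate
5 | [(2S,3S)-3-ethenyl-2-methyloxiran-2-yl]methanol | OC[C@]1(C)O[C@H]1C=C | intermediate
6 | (3R,4S)-4,5-dihydroxy-4-methylpent-1-en-3-yl benzoate | OC[C@](C)(O)[C@H](OC(=O)c1ccccc1)C=C | intermediate
7 | (2S,3R)-2-methylpent-4-ene-1,2,3-triol | OC[C@](C)(O)[C@H](O)C=C | intermediate
8 | (2S,3R)-2-methyl-1,2,3-tris(triethylsilyloxy)pent-4-ene | CC[Si](CC)(CC)OC[C@](C)(O[Si](CC)(CC)CC)[C@H](O[Si](CC)(CC)CC)C=C | intermediate
9 | (2R,3R)-2-methyl-2,3-bis(triethylsilyloxy)pent-4-enal | O=C[C@](C)(O[Si](CC)(CC)CC)[C@H](O[Si](CC)(CC)CC)C=C | intermediate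
10 | 2-[(4-methoxyphenyl)methoxy]acetaldehyde | COc1ccc(COCC=O)cc1 | starting material
11 | rac-1-[(4-methoxyphenyl)methoxy]-4-(trimethylsilyl)but-3-yn-2-ol | COc1ccc(COCC(O)C#C[Si](C)(C)C)cc1 | intermediate
12 | 1-[(4-methoxyphenyl)methoxy]-4-(trimethylsilyl)but-3-yn-2-one | COc1ccc(COCC(=O)C#C[Si](C)(C)C)cc1 | intermediate
13 | (2R)-1-[(4-methoxyphenyl)methoxy]-4-(trimethylsilyl)but-3-yn-2-ol | COc1ccc(COC[C@H](O)C#C[Si](C)(C)C)cc1 | intermediate
14 | (2R)-1-[(4-methoxyphenyl)methoxy]-4-(trimethylsilyl)but-3-yn-2-yl methanesulfonate | COc1ccc(COC[C@H](OS(C)(=O)=O)C#C[Si](C)(C)C)cc1 | intermediate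
15 | ethyl{(aR)-4-[(4-methoxyphenyl)methoxy]-1-(trimethylsilyl)buta-1,2-dien-1-yl}zinc, formed in the flask in step 12 | CC[Zn]C([Si](C)(C)C)=[C@]=C([H])COCc1ccc(OC)cc1 | intermediate
16 | (2S,3R,4S,5R)-1-[(4-methoxyphenyl)methoxy]-4-methyl-4,5-bis(triethylsilyloxy)-2-[(trimethylsilyl)ethynyl]hept-6-en-3-ol | COc1ccc(COC[C@H](C#C[Si](C)(C)C)[C@@H](O)[C@](C)(O[Si](CC)(CC)CC)[C@H](O[Si](CC)(CC)CC)C=C)cc1 | intermediate
17 | 1-methoxy-4-({[(2S,3R,4R,5R)-4-methyl-3,4,5-tris(triethylsilyloxy)-2-[(trimethylsilyl)ethynyl]hept-6-en-1-yl]oxy}methyl)benzene | COc1ccc(COC[C@H](C#C[Si](C)(C)C)[C@@H](O[Si](CC)(CC)CC)[C@](C)(O[Si](CC)(CC)CC)[C@H](O[Si](CC)(CC)CC)C=C)cc1 | intermediate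
18 | (2S,3R,4R,5R)-4-methyl-3,4,5-tris(triethylsilyloxy)-2-[(trimethylsilyl)ethynyl]hept-6-en-1-ol | OC[C@H](C#C[Si](C)(C)C)[C@@H](O[Si](CC)(CC)CC)[C@](C)(O[Si](CC)(CC)CC)[C@H](O[Si](CC)(CC)CC)C=C | intermediate
19 | D-isoleucine, (2R,3R)-2-amino-3-methylpentanoic acid | CC[C@@H](C)[C@@H](N)C(=O)O | starting material
20 | (3S)-3-[(2R)-butan-2-yl]oxiran-2-one, formed in the flask in step 15 | CC[C@@H](C)[C@@H]1OC1=O | intermediate
21 | (2R,3R)-2-hydroxy-3-methylpentanoic acid | CC[C@@H](C)[C@@H](O)C(=O)O | intermediate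
22 | (3R,4R)-3-hydroxy-4-methylhexan-2-one | CC[C@@H](C)[C@@H](O)C(C)=O | intermediate
23 | (3R,4R,5R)-3,5-dimethylhept-1-ene-3,4-diol | CC[C@@H](C)[C@@H](O)[C@](C)(O)C=C | intermediate
24 | methyl (2E,4R,5R,6R)-4,5-dihydroxy-4,6-dimethyloct-2-enoate | CC[C@@H](C)[C@@H](O)[C@](C)(O)/C=C/C(=O)OC | intermediate
25 | methyl (2E,4R,5R,6R)-4,6-dimethyl-4,5-bis(triethylsilyloxy)oct-2-enoate | CC[C@@H](C)[C@@H](O[Si](CC)(CC)CC)[C@](C)(O[Si](CC)(CC)CC)/C=C/C(=O)OC | intermediate
26 | (2E,4R,5R,6R)-4,6-dimethyl-4,5-bis(triethylsilyloxy)oct-2-enoic acid | CC[C@@H](C)[C@@H](O[Si](CC)(CC)CC)[C@](C)(O[Si](CC)(CC)CC)/C=C/C(=O)O | intermediate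
27 | (2S,3R,4R,5R)-4-methyl-3,4,5-tris(triethylsilyloxy)-2-[(trimethylsilyl)ethynyl]hept-6-en-1-yl (2E,4R,5R,6R)-4,6-dimethyl-4,5-bis(triethylsilyloxy)oct-2-enoate | CC[C@@H](C)[C@@H](O[Si](CC)(CC)CC)[C@](C)(O[Si](CC)(CC)CC)/C=C/C(=O)OC[C@H](C#C[Si](C)(C)C)[C@@H](O[Si](CC)(CC)CC)[C@](C)(O[Si](CC)(CC)CC)[C@H](O[Si](CC)(CC)CC)C=C | intermediate
28 | C3 methylene enol ether of 27 (2-alkoxy-1,3-diene, silylalkyne) | CC[C@@H](C)[C@@H](O[Si](CC)(CC)CC)[C@](C)(O[Si](CC)(CC)CC)/C=C/C(=C)OC[C@H](C#C[Si](C)(C)C)[C@@H](O[Si](CC)(CC)CC)[C@](C)(O[Si](CC)(CC)CC)[C@H](O[Si](CC)(CC)CC)C=C | intermediate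
29 | open-chain cascade precursor: C8a-ethynyl, C5-vinyl, C3 methylene enol ether, five OSiEt3 groups | CC[C@@H](C)[C@@H](O[Si](CC)(CC)CC)[C@](C)(O[Si](CC)(CC)CC)/C=C/C(=C)OC[C@H](C#C)[C@@H](O[Si](CC)(CC)CC)[C@](C)(O[Si](CC)(CC)CC)[C@H](O[Si](CC)(CC)CC)C=C | intermediate
30 | (6R,7R,8R,8aS)-3-[(1E,3R,4R,5R)-3,5-dimethyl-3,4-bis(triethylsilyloxy)hept-1-en-1-yl]-7-methyl-6,7,8-tris(triethylsilyloxy)-6,7,8,8a-tetrahydro-1H-isochromene | CC[C@@H](C)[C@@H](O[Si](CC)(CC)CC)[C@](C)(O[Si](CC)(CC)CC)/C=C/C1=CC2=C[C@@H](O[Si](CC)(CC)CC)[C@@](C)(O[Si](CC)(CC)CC)[C@H](O[Si](CC)(CC)CC)[C@@H]2CO1 | intermediate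
31 | (6R,7R,8R,8aS)-3-[(1E,3R,4R,5R)-3,4-dihydroxy-3,5-dimethylhept-1-en-1-yl]-7-methyl-6,7,8,8a-tetrahydro-1H-isochromene-6,7,8-triol | CC[C@@H](C)[C@@H](O)[C@](C)(O)/C=C/C1=CC2=C[C@@H](O)[C@@](C)(O)[C@H](O)[C@@H]2CO1 | intermediate
32 | (7S,8R,8aS)-3-[(1E,3R,4R,5R)-3,4-dihydroxy-3,5-dimethylhept-1-en-1-yl]-7,8-dihydroxy-7-methyl-1,7,8,8a-tetrahydro-6H-isochromen-6-one | CC[C@@H](C)[C@@H](O)[C@](C)(O)/C=C/C1=CC2=CC(=O)[C@@](C)(O)[C@H](O)[C@@H]2CO1 | target

**Step count and risks**

Total step count: 26. Longest linear sequence: 16 steps (steps 1–7, 12–14 and 21–26, from acrolein).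

Step 24. The ruthenium carbene may be consumed by the terminal alkyne (oligomerisation, or loading at the alkyne) before the C5 vinyl group engages, or the cascade may stop once ring A has closed. The fallback sets out from 29 and comes back at 30. An ethylene–alkyne cross-metathesis (second-generation Grubbs catalyst, ethylene at 1 atm, CH2Cl2, rt) takes the alkyne out of the ring-closing event by converting the C8a ethynyl group into a buta-1,3-dien-2-yl group, which should give the tetraene F1. Two ordinary olefin ring-closing metatheses (second-generation Hoveyda–Grubbs catalyst, toluene, 80 °C) then join the inner diene carbon to C5 (ring A) and the diene terminus to the enol ether carbon C3 (ring B), each with loss of ethylene, to give 30.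

Step 12. Addition to the neopentyl-type aldehyde may be slow, and the C8 face may leak because reagent control has to override the Felkin–Anh/Cornforth preference of the α-silyloxy aldehyde. The fallback sets out from 4 (with mesylate 14) and comes back at 17; it moves the allenylzinc addition to a small achiral aldehyde and sets C7 afterwards.
- MnO2 oxidation of dienol 4 gives (2E)-2-methylpenta-2,4-dienal F2.
- Allenylzinc 15, generated from 14 as in step 12, adds to F2 under pure reagent control and should give the anti homopropargylic dienol F3.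
- Shi epoxidation (Oxone, buffered MeCN/H2O, 0 °C, with the enantiomer of the fructose-derived ketone, the one the spiro transition-state model assigns to this face) epoxidises the trisubstituted alkene and sets C7 in the vinyl epoxy alcohol F4.
- Ti(OiPr)4/PhCO2H opens F4 at the allylic C6 with inversion to the benzoate F5.
- DIBAL-H removes the benzoate without touching the alkynylsilane and gives the triol F6.
- TESOTf/2,6-lutidine then gives 17.

Step 22. The titanium methylidene may add to the silylalkyne, or the 2-alkoxy-1,3-diene may hydrolyse or polymerise on heating and isolation. The fallback sets out from 27 and comes back at 30, bypassing 28 and 29, so that no alkyne ever meets a titanium carbene and no acyclic enol ether is isolated.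
- AgNO3/2,6-lutidine in aqueous acetone removes the alkynyl silyl group to give the terminal alkyne ester F7.
- Ring-closing enyne metathesis under ethylene (second-generation Grubbs catalyst, CH2Cl2, 40 °C) closes ring A and should give the 1-vinylcyclohexene ester F8.
- A titanium-mediated olefinic ester cyclisation (reduced titanium ethylidene from TiCl4, TMEDA, Zn, PbCl2 and CH3CHBr2, THF, 65 °C) then joins the diene terminus C4 to the ester carbonyl carbon C3 and forms the ring B enol ether of 30 directly.

Further compounds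

F1 | step 24 | C8a buta-1,3-dien-2-yl analogue of 29 (tetraene enol ether) | CC[C@@H](C)[C@@H](O[Si](CC)(CC)CC)[C@](C)(O[Si](CC)(CC)CC)/C=C/C(=C)OC[C@H](C(=C)C=C)[C@@H](O[Si](CC)(CC)CC)[C@](C)(O[Si](CC)(CC)CC)[C@H](O[Si](CC)(CC)CC)C=C
F2 | step 12 | (2E)-2-methylpenta-2,4-dienal | O=C/C(C)=C/C=C
F3 | step 12 | anti homopropargylic dienol: 16 with C7=C6 as an (E)-alkene in place of the two silyloxy carbons | COc1ccc(COC[C@H](C#C[Si](C)(C)C)[C@@H](O)/C(C)=C/C=C)cc1
F4 | step 12 | C6–C7 vinyl epoxy alcohol derived from F3 | COc1ccc(COC[C@H](C#C[Si](C)(C)C)[C@@H](O)[C@]2(C)O[C@H]2C=C)cc1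
F5 | step 12 | C6 benzoate, C7 and C8 free hydroxyls | COc1ccc(COC[C@H](C#C[Si](C)(C)C)[C@@H](O)[C@](C)(O)[C@H](OC(=O)c2ccccc2)C=C)cc1
F6 | step 12 | C6, C7, C8 triol (17 without its three triethylsilyl groups) | COc1ccc(COC[C@H](C#C[Si](C)(C)C)[C@@H](O)[C@](C)(O)[C@H](O)C=C)cc1
F7 | step 22 | terminal alkyne ester (27 without the alkynyl SiMe3 group) | CC[C@@H](C)[C@@H](O[Si](CC)(CC)CC)[C@](C)(O[Si](CC)(CC)CC)/C=C/C(=O)OC[C@H](C#C)[C@@H](O[Si](CC)(CC)CC)[C@](C)(O[Si](CC)(CC)CC)[C@H](O[Si](CC)(CC)CC)C=C
F8 | step 22 | ring A 1-vinylcyclohexene ester (C4a=C5 closed, C4 vinyl, ester on C1) | CC[C@@H](C)[C@@H](O[Si](CC)(CC)CC)[C@](C)(O[Si](CC)(CC)CC)/C=C/C(=O)OC[C@@H]1C(C=C)=C[C@@H](O[Si](CC)(CC)CC)[C@@](C)(O[Si](CC)(CC)CC)[C@@H]1O[Si](CC)(CC)CC
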